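**Plan**

- Retrosynthesis (target ring atoms: C1 carbonyl, C2=C3, C4 methoxy carbon, C5 methylene, C6 quaternary carbon): remove the silyl group, add methanol back across C2=C3 to put a methoxy group on C3, cut the C6–allyl bond (enolate allylation), then excise C6 from the ring (C5–C6 by retro 1,2-shift, C1–C6 by retro carbanion addition).
- Enabling feature: ring atoms C1–C5 with trans methoxy groups on C3 and C4 form a C2-symmetric cyclopentanone. Its two C(=O)–CH2 bonds are equivalent, so C6 can be inserted without a regiochemical choice, and the C2=C3 alkene is latent in the C3 methoxy group.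
- Forward: the ketone is made from diethyl D-tartrate (4 steps). The side chain is made from 3,4,5-trimethoxybenzaldehyde (anti-crotylation, silylation, alkene cleavage, gem-dibromination). In one flask the dibromoalkyllithium adds to the ketone, the five-membered ring becomes the six-membered ring by a β-oxido carbenoid 1,2-shift, and the enolate formed is allylated. Loss of methanol and desilylation finish the route.
- Stereochemistry: C4 comes from D-tartaric acid. The carbinol and methyl-bearing carbons come from a reagent-controlled (E)-crotylboration. C6 is set in the allylation under substrate control (axial attack trans to the C4 methoxy group, reinforced by allylic 1,3-strain in the side chain).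

Key step: step 9

Assumption: the (E)-crotylborane made from (+)-α-pinene is taken to give the (1S,2S) alcohol with aromatic aldehydes; should the sense be the reverse, the reagent from (−)-α-pinene is used instead.

Step 1
Reactants: 1 diethyl D-tartrate
Product: 2 diethyl (2S,3S)-2,3-dimethoxybutanedioate
Conditions: MeI, Ag2O, Et2O, reflux
Reagents that add atoms: iodomethane, CI
Why: Purdie methylation (O-alkylation of both secondary hydroxyl groups by MeI on Ag2O) runs under non-basic conditions, so the stereocenters α to the esters are not epimerised and no new stereocenter forms.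

Step 2
Reactants: 2 diethyl (2S,3S)-2,3-dimethoxybutanedioate
Product: 3 (2R,3R)-2,3-dimethoxybutane-1,4-diol
Conditions: LiAlH4, THF, 0 °C to reflux
Reagents that add atoms: none
Why: Hydride reduction of both esters to primary alcohols (LiAlH4 ester reduction) leaves the methoxy-bearing carbons untouched; the descriptor changes from S to R through substituent priority only.

Step 3
Reactants: 3 (2R,3R)-2,3-dimethoxybutane-1,4-diol
Product: 4 (2S,3S)-1,4-diiodo-2,3-dimethoxybutane
Conditions: I2, PPh3, imidazole, CH2Cl2, 0 °C to rt
Reagents that add atoms: iodine, II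
Why: Appel-type iodination replaces both primary hydroxyl groups by SN2 displacement of the oxyphosphonium group at CH2, away from the stereocenters (the descriptor again changes by priority only).

Step 4
Reactants: 4 (2S,3S)-1,4-diiodo-2,3-dimethoxybutane
Product: 6 (3R,4R)-3,4-dimethoxycyclopentan-1-one, via tosyl isocyanide 5 (not isolated)
Conditions: TosMIC, NaH, DMSO/Et2O, 0 °C to rt; then 2 M HCl, Et2O, rt
Reagents that add atoms: tosylmethyl isocyanide (TosMIC), Cc1ccc(cc1)S(=O)(=O)C[N+]#[C-]; water, O
Why: In the van Leusen ketone synthesis the TosMIC anion is alkylated twice by the 1,4-diiodide (the second time 5-exo-tet) and acid hydrolysis of the α-sulfonyl isocyanide releases the ketone, so the carbonyl carbon arrives as a formaldehyde dianion equivalent and the two stereocenters are not involved.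

Step 5
Reactants: 7 3,4,5-trimethoxybenzaldehyde
Product: 8 (1S,2S)-2-methyl-1-(3,4,5-trimethoxyphenyl)but-3-en-1-ol
Conditions: trans-2-butene, KOt-Bu, n-BuLi, THF, −78 to −45 °C; (−)-Ipc2BOMe [from (+)-α-pinene], −78 °C; BF3·OEt2; then 7, −78 °C; NaOH, H2O2, 0 °C to rt
Reagents that add atoms: trans-2-butene, C/C=C/C
Why: In the Brown crotylation the (E)-crotylborane reacts through a closed chair (Zimmerman–Traxler) transition state, so the E geometry fixes the anti methyl/hydroxyl relationship and the isopinocampheyl groups fix the absolute sense, setting both new stereocenters as 1S,2S under reagent control.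

Step 6
Reactants: 8 (1S,2S)-2-methyl-1-(3,4,5-trimethoxyphenyl)but-3-en-1-ol
Product: 9 tert-butyldimethyl{[(1S,2S)-2-methyl-1-(3,4,5-trimethoxyphenyl)but-3-en-1-yl]oxy}silane
Conditions: TBSOTf, 2,6-lutidine, CH2Cl2, −78 to 0 °C
Reagents that add atoms: tert-butyldimethylsilyl trifluoromethanesulfonate, CC(C)(C)[Si](C)(C)OS(=O)(=O)C(F)(F)F
Why: O-silylation of the hindered secondary benzylic alcohol by the silyl triflate gives a bulky, non-chelating ether that should survive the organolithium steps and later serves as the large group in the allylation.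

Step 7
Reactants: 9 tert-butyldimethyl{[(1S,2S)-2-methyl-1-(3,4,5-trimethoxyphenyl)but-3-en-1-yl]oxy}silane
Product: 10 (2R,3S)-3-{[tert-butyl(dimethyl)silyl]oxy}-2-methyl-3-(3,4,5-trimethoxyphenyl)propanal
Conditions: OsO4 (cat.), NaIO4, 2,6-lutidine, dioxane/H2O, rt
Reagents that add atoms: osmium tetroxide, O=[Os](=O)(=O)=O (transfers the oxygen and is regenerated); sodium periodate, [Na+].[O-]I(=O)(=O)=O
Why: Lemieux–Johnson oxidation (OsO4-catalysed dihydroxylation of the terminal alkene and periodate cleavage) gives the aldehyde without ozone, which could attack the trimethoxyarene, and the lutidine buffer should prevent epimerisation of the α-carbon (its descriptor becomes R by priority only).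

Step 8
Reactants: 10 (2R,3S)-3-{[tert-butyl(dimethyl)silyl]oxy}-2-methyl-3-(3,4,5-trimethoxyphenyl)propanal
Product: 11 tert-butyl{[(1S,2R)-3,3-dibromo-2-methyl-1-(3,4,5-trimethoxyphenyl)propyl]oxy}dimethylsilane
Conditions: (PhO)3P, Br2, Et3N, CH2Cl2, −78 °C to rt
Reagents that add atoms: bromine, BrBr
Why: Deoxygenative gem-dibromination by the bromophosphonium species from triphenyl phosphite and bromine replaces C=O by CBr2 at low temperature, and Et3N scavenges acid so that the silyl ether and the α-stereocenter should survive.

Step 9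
Reactants: 11 tert-butyl{[(1S,2R)-3,3-dibromo-2-methyl-1-(3,4,5-trimethoxyphenyl)propyl]oxy}dimethylsilane; 6 (3R,4R)-3,4-dimethoxycyclopentan-1-one
Product: 16 (2R,4R,5R)-2-[(1S,2S)-1-{[tert-butyl(dimethyl)silyl]oxy}-1-(3,4,5-trimethoxyphenyl)propan-2-yl]-4,5-dimethoxy-2-(prop-2-en-1-yl)cyclohexan-1-one, via dibromoalkyllithium 12 (not isolated), via lithium alkoxide 13 (not isolated), via bromo lithio carbenoid 14 (not isolated), via lithium enolate 15 (not isolated)
Conditions: lithium 2,2,6,6-tetramethylpiperidide, THF/Et2O, −100 °C; then 6, −100 °C; then n-BuLi (1.1 equiv), −100 to −20 °C; then DMPU, allyl bromide, −78 to 0 °C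
Reagents that add atoms: allyl bromide, C=CCBr
Why: Lithium 2,2,6,6-tetramethylpiperidide removes the CHBr2 proton of 11 at −100 °C, dibromoalkyllithium 12 adds to the carbonyl group of 6 (the two faces of the C2-symmetric ketone are homotopic, so alkoxide 13 is a single compound), and n-BuLi then exchanges one bromine of 13 for lithium to give β-oxido carbenoid 14, in which a ring CH2 migrates from the carbinol carbon to the carbenoid carbon as bromide leaves, so the five-membered ring becomes six-membered and the inserted carbon becomes the nucleophilic carbon of enolate 15. The closest known reaction type is the β-oxido carbenoid ring enlargement of dibromoalkyl carbinolates, a Tiffeneau–Demjanov-type homologation under basic conditions, with alkylation of the regiodefined enolate in the same flask. No ring is closed by joining remote atoms; the ring grows by one-carbon insertion into a C(=O)–CH2 bond, and because 6 is C2-symmetric either α-CH2 gives the same enolate, so no regioisomer can form. The only new stereocenter, the quaternary carbon (C2 of 16, C6 of the target), is set in the C-allylation under substrate control: axial attack on the half-chair enolate that keeps both methoxy groups equatorial puts the allyl group trans to the methoxy group that is kept, and allylic 1,3-strain with the O–Li group holds the side-chain C–H in the enolate plane so that this same face is the one anti to the silyloxybenzyl group and syn to methyl, which should give R. The step needs the enolate to stay on the substituted side, since an enolate on the CH2 side would expel the neighbouring methoxy group; the carbenoid shift forms only the substituted enolate, and the hindered amine set free should be deprotonated too slowly by n-BuLi at −100 °C to compete with bromine–lithium exchange, so no amide base remains at the alkylation stage. O-allylation is the main competing path, which DMPU and the soft allyl bromide should disfavour.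

Step 10
Reactants: 16 (2R,4R,5R)-2-[(1S,2S)-1-{[tert-butyl(dimethyl)silyl]oxy}-1-(3,4,5-trimethoxyphenyl)propan-2-yl]-4,5-dimethoxy-2-(prop-2-en-1-yl)cyclohexan-1-one
Product: 17 (4R,6R)-6-[(1S,2S)-1-{[tert-butyl(dimethyl)silyl]oxy}-1-(3,4,5-trimethoxyphenyl)propan-2-yl]-4-methoxy-6-(prop-2-en-1-yl)cyclohex-2-en-1-one
Conditions: DBU, CH2Cl2, 0 °C to rt
Reagents that add atoms: none
Why: E1cB elimination: only the CH2 next to the ketone can be deprotonated (the other α-carbon is quaternary), and this enolate expels the β-methoxy group at C5 of 16 to give the conjugated enone, while the methoxy stereocenter at C4, which is not on the elimination path, is retained.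

Step 11
Reactants: 17 (4R,6R)-6-[(1S,2S)-1-{[tert-butyl(dimethyl)silyl]oxy}-1-(3,4,5-trimethoxyphenyl)propan-2-yl]-4-methoxy-6-(prop-2-en-1-yl)cyclohex-2-en-1-one
Product: 18 (4R,6R)-6-[(1S,2S)-1-hydroxy-1-(3,4,5-trimethoxyphenyl)propan-2-yl]-4-methoxy-6-(prop-2-en-1-yl)cyclohex-2-en-1-one (CNP0167650.2)
Conditions: HF·pyridine, THF, 0 °C to rt
Reagents that add atoms: none
Why: Fluoride cleavage of the Si–O bond (desilylation) under weakly acidic, buffered conditions should free the benzylic alcohol without epimerising the γ-carbon of the enone or touching the allyl group.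

**Compound list**

1 | diethyl D-tartrate, diethyl (2S,3S)-2,3-dihydroxybutanedioate | CCOC(=O)[C@@H](O)[C@H](O)C(=O)OCC | starting material
2 | diethyl (2S,3S)-2,3-dimethoxybutanedioate | CCOC(=O)[C@@H](OC)[C@H](OC)C(=O)OCC | intermediate
3 | (2R,3R)-2,3-dimethoxybutane-1,4-diol | OC[C@@H](OC)[C@H](OC)CO | intermediate
4 | (2S,3S)-1,4-diiodo-2,3-dimethoxybutane | IC[C@@H](OC)[C@H](OC)CI | intermediate
5 | (3R,4R)-1-isocyano-3,4-dimethoxy-1-[(4-methylphenyl)sulfonyl]cyclopentane | [C-]#[N+]C1(S(=O)(=O)c2ccc(C)cc2)C[C@@H](OC)[C@H](OC)C1 | intermediate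
6 | (3R,4R)-3,4-dimethoxycyclopentan-1-one | O=C1C[C@@H](OC)[C@H](OC)C1 | intermediate
7 | 3,4,5-trimethoxybenzaldehyde | O=Cc1cc(OC)c(OC)c(OC)c1 | starting material
8 | (1S,2S)-2-methyl-1-(3,4,5-trimethoxyphenyl)but-3-en-1-ol | C=C[C@H](C)[C@H](O)c1cc(OC)c(OC)c(OC)c1 | intermediate
9 | tert-butyldimethyl{[(1S,2S)-2-methyl-1-(3,4,5-trimethoxyphenyl)but-3-en-1-yl]oxy}silane | C=C[C@H](C)[C@H](O[Si](C)(C)C(C)(C)C)c1cc(OC)c(OC)c(OC)c1 | intermediate
10 | (2R,3S)-3-{[tert-butyl(dimethyl)silyl]oxy}-2-methyl-3-(3,4,5-trimethoxyphenyl)propanal | O=C[C@H](C)[C@H](O[Si](C)(C)C(C)(C)C)c1cc(OC)c(OC)c(OC)c1 | intermediate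
11 | tert-butyl{[(1S,2R)-3,3-dibromo-2-methyl-1-(3,4,5-trimethoxyphenyl)propyl]oxy}dimethylsilane | BrC(Br)[C@H](C)[C@H](O[Si](C)(C)C(C)(C)C)c1cc(OC)c(OC)c(OC)c1 | intermediate
12 | 1,1-dibromo-1-lithio derivative of 11 (dibromoalkyllithium) | [Li]C(Br)(Br)[C@H](C)[C@H](O[Si](C)(C)C(C)(C)C)c1cc(OC)c(OC)c(OC)c1 | intermediate
13 | lithium (3R,4R)-1-[(2R,3S)-1,1-dibromo-3-{[tert-butyl(dimethyl)silyl]oxy}-2-methyl-3-(3,4,5-trimethoxyphenyl)propyl]-3,4-dimethoxycyclopentan-1-olate | [Li]OC1(C(Br)(Br)[C@H](C)[C@H](O[Si](C)(C)C(C)(C)C)c2cc(OC)c(OC)c(OC)c2)C[C@@H](OC)[C@H](OC)C1 | intermediate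
14 | β-oxido carbenoid (1-bromo-1-lithioalkyl lithium cyclopentanolate derived from 13; carbenoid carbon configuration undefined) | [Li]OC1(C([Li])(Br)[C@H](C)[C@H](O[Si](C)(C)C(C)(C)C)c2cc(OC)c(OC)c(OC)c2)C[C@@H](OC)[C@H](OC)C1 | intermediate
15 | lithium (4R,5R)-2-[(1S,2S)-1-{[tert-butyl(dimethyl)silyl]oxy}-1-(3,4,5-trimethoxyphenyl)propan-2-yl]-4,5-dimethoxycyclohex-1-en-1-olate | [Li]OC1=C([C@H](C)[C@H](O[Si](C)(C)C(C)(C)C)c2cc(OC)c(OC)c(OC)c2)C[C@@H](OC)[C@H](OC)C1 | intermediate
16 | (2R,4R,5R)-2-[(1S,2S)-1-{[tert-butyl(dimethyl)silyl]oxy}-1-(3,4,5-trimethoxyphenyl)propan-2-yl]-4,5-dimethoxy-2-(prop-2-en-1-yl)cyclohexan-1-one | C=CC[C@]1([C@H](C)[C@H](O[Si](C)(C)C(C)(C)C)c2cc(OC)c(OC)c(OC)c2)C[C@@H](OC)[C@H](OC)CC1=O | intermediate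
17 | (4R,6R)-6-[(1S,2S)-1-{[tert-butyl(dimethyl)silyl]oxy}-1-(3,4,5-trimethoxyphenyl)propan-2-yl]-4-methoxy-6-(prop-2-en-1-yl)cyclohex-2-en-1-one | C=CC[C@]1([C@H](C)[C@H](O[Si](C)(C)C(C)(C)C)c2cc(OC)c(OC)c(OC)c2)C[C@@H](OC)C=CC1=O | intermediate
18 | (4R,6R)-6-[(1S,2S)-1-hydroxy-1-(3,4,5-trimethoxyphenyl)propan-2-yl]-4-methoxy-6-(prop-2-en-1-yl)cyclohex-2-en-1-one | C=CC[C@]1([C@H](C)[C@H](O)c2cc(OC)c(OC)c(OC)c2)C[C@@H](OC)C=CC1=O | target

**Step count**

Total steps: 11. Longest linear sequence: 7 (steps 5 to 11; the branch through steps 1 to 4 and 9 to 11 is equally long).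

**Steps most likely to fail**

Step 9. The hindered, basic carbanion 12 may abstract a proton from ketone 6 instead of adding to it, and the enolate so formed would lose methanol. Carbenoid 14 may be protonated by the amine before the 1,2-shift. The hindered tetrasubstituted enolate 15 may react at oxygen or with incomplete facial selectivity. The fallback sets out from aldehyde 10 and ketone 6 and comes back at 17, with the carbon–carbon bond formed under non-basic conditions. Aldehyde 10 is condensed with 1,2-bis(tert-butyldimethylsilyl)hydrazine (Sc(OTf)3 cat., CH2Cl2) to the N-silyl hydrazone F1. F1 is oxidised at −78 °C with (difluoroiodo)benzene and 2-chloropyridine to the diazoalkane F2. Sc(OTf)3-catalysed addition of F2 to 6 and 1,2-shift with loss of nitrogen (Tiffeneau–Demjanov-type homologation; again either α-CH2 gives the same product) should give the 2-substituted 4,5-dimethoxycyclohexanone F3 as a mixture at the new methine. DBU then removes methanol to give the 6-substituted 4-methoxycyclohex-2-enone F4. Kinetic deprotonation of F4 at the α′ methine with LiN(i-Pr)2 (THF, −78 °C) and alkylation with allyl bromide/DMPU should give 17, the allyl group being expected to enter anti to the silyloxybenzyl group and trans to the C4 methoxy group.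

Step 8. Enolisation of the α-branched aldehyde during halophosphonium activation may epimerise the methyl-bearing carbon or lead to a vinyl bromide, and acid formed may cleave the silyl ether. The fallback sets out from 10 and comes back at 11. The aldehyde is converted with hydrazine hydrate (EtOH, 0 °C) into hydrazone F5, which is treated with CuBr2 and LiOt-Bu in THF. Oxidation to the diazo compound and bromine transfer from CuBr2 with loss of nitrogen should give gem-dibromide 11 without an oxophilic phosphorus reagent or free acid.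

Step 10. Loss of methanol may be slow with an amine base, and under more forcing basic conditions the enone may be deprotonated at its γ-carbon, which would scramble the methoxy-bearing stereocenter. The fallback sets out from 16 and comes back at 17 without a basic elimination. Ketone 16 is converted with TMSOTf and Et3N (CH2Cl2, 0 °C) into the trimethylsilyl enol ether F6, which can only form toward the CH2 group. Brief treatment of F6 with dilute HCl in THF at 0 °C should ionise the allylic methoxy group next to the enol ether and collapse the silyloxy allyl cation to enone 17, as in the unmasking of β-methoxy silyl enol ethers from Danishefsky-type dienes.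

**Further compounds**

F1 | step 9 | N-(tert-butyldimethylsilyl)hydrazone of aldehyde 10 | CC(C)(C)[Si](C)(C)N/N=C/[C@H](C)[C@H](O[Si](C)(C)C(C)(C)C)c1cc(OC)c(OC)c(OC)c1
F2 | step 9 | diazoalkane from F1, tert-butyl{[(1S,2S)-3-diazo-2-methyl-1-(3,4,5-trimethoxyphenyl)propyl]oxy}dimethylsilane | [N-]=[N+]=C[C@H](C)[C@H](O[Si](C)(C)C(C)(C)C)c1cc(OC)c(OC)c(OC)c1
F3 | step 9 | (4R,5R)-2-[(1S,2S)-1-{[tert-butyl(dimethyl)silyl]oxy}-1-(3,4,5-trimethoxyphenyl)propan-2-yl]-4,5-dimethoxycyclohexan-1-one (mixture at C2) | C1([C@H](C)[C@H](O[Si](C)(C)C(C)(C)C)c2cc(OC)c(OC)c(OC)c2)C[C@@H](OC)[C@H](OC)CC1=O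
F4 | step 9 | (4R)-6-[(1S,2S)-1-{[tert-butyl(dimethyl)silyl]oxy}-1-(3,4,5-trimethoxyphenyl)propan-2-yl]-4-methoxycyclohex-2-en-1-one (mixture at C6) | C1([C@H](C)[C@H](O[Si](C)(C)C(C)(C)C)c2cc(OC)c(OC)c(OC)c2)C[C@@H](OC)C=CC1=O
F5 | step 8 | hydrazone of aldehyde 10 | N/N=C/[C@H](C)[C@H](O[Si](C)(C)C(C)(C)C)c1cc(OC)c(OC)c(OC)c1
F6 | step 10 | trimethylsilyl enol ether of ketone 16 (silyloxyalkene toward the former CH2 group; stereocenters as in 16) | C=CC[C@]1([C@H](C)[C@H](O[Si](C)(C)C(C)(C)C)c2cc(OC)c(OC)c(OC)c2)C[C@@H](OC)[C@H](OC)C=C1O[Si](C)(C)C
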